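**Plan**

1. Retrosynthesis: the lactone bond C1–O(C14) is cut first, then the oxirane bonds C11–C12 and C11–O. This divides the seco chain into a C1–C11 allylic sulfonium salt and a C12–C23 aldehyde. Further cuts are C4–C5 and C9=C10 in the first half, and C14–C15 and C18=C19 in the second.
2. Enabling feature: the trans-oxirane C11–O–C12 carries the (E)-alkene C9=C10 on C11 and the methylene C13 on C12. This is the pattern left when an allylic sulfonium ylide adds to an aliphatic aldehyde.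
3. Forward, C1–C11: a tartrate-derived C5–C9 alkenyl iodide is coupled with a C1–C4 alkylzinc (Negishi), a Wittig reaction adds C10–C11, and the allylic bromide alkylates (2R,5R)-2,5-dimethylthiolane.
4. Forward, C12–C23: a Julia–Kocienski olefination builds the C15–C23 dienal and a γ-alkoxyallylboration adds C12–C14. The ylide epoxidation then joins the halves and closes the oxirane (first ring); Yamaguchi lactonisation closes the 15-membered ring last.
5. Stereochemistry: C7/C8 come from diethyl L-tartrate; C3 and C17 both from (R)-2-methylsuccinic acid 4-methyl ester; C14/C15 from the Ipc2B reagent; C11/C12 from the thiolane ylide. The (E)-alkenes come from Takai, Wittig and Julia–Kocienski reactions and a dissolving-metal alkyne reduction.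

Key step: step 28

Assumption: the ylide of the (2R,5R)-thiolanium salt is taken to attack aldehydes with the facial sense of the corresponding benzylic ylides, which leads to (S,S)-oxiranes; should the sense be the reverse, the sulfide from (2R,5R)-hexane-2,5-diol would be used in steps 1, 2, 16 and 28.

Abbreviations: TBS = tert-butyldimethylsilyl; PMB = 4-methoxybenzyl; PT = 1-phenyl-1H-tetrazol-5-yl; Ipc = isopinocampheyl; DMAP = 4-(dimethylamino)pyridine; DIAD = diisopropyl azodicarboxylate; DDQ = 2,3-dichloro-5,6-dicyano-1,4-benzoquinone. Atom numbers C1–C23 are those of the target.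

**Chiral sulfide**

Step 1
Reactants: 1 (2S,5S)-hexane-2,5-diol
Product: 2 (2S,5S)-hexane-2,5-diyl dimethanesulfonate
Conditions: MsCl, Et3N, CH2Cl2, 0 °C
Reagents that add atoms: methanesulfonyl chloride, CS(=O)(=O)Cl
Why: O-sulfonylation (mesylation) of both secondary alcohols proceeds with retention and turns them into leaving groups for the double displacement.

Step 2
Reactants: 2 (2S,5S)-hexane-2,5-diyl dimethanesulfonate
Product: 3 (2R,5R)-2,5-dimethylthiolane
Conditions: Na2S·9H2O, DMSO, rt to 50 °C; distillation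
Reagents that add atoms: sodium sulfide, [Na+].[Na+].[S-2]
Why: Two successive SN2 displacements by sulfide (inter- then intramolecular, 5-exo-tet) invert both carbinol centres, so the (2S,5S)-dimesylate should give the (2R,5R)-thiolane.

**C1–C11 sulfonium salt**

Step 3
Reactants: 4 (2R)-4-methoxy-2-methyl-4-oxobutanoic acid
Product: 5 methyl (3R)-4-hydroxy-3-methylbutanoate
Conditions: BH3·THF, THF, −15 °C to 0 °C; MeOH quench
Reagents that add atoms: none
Why: Borane reduces the carboxylic acid chemoselectively beside the methyl ester and leaves the stereocentre untouched; the hydroxy ester is used at once because it lactonises on standing.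

Step 4
Reactants: 5 methyl (3R)-4-hydroxy-3-methylbutanoate
Product: 6 methyl (3R)-4-iodo-3-methylbutanoate
Conditions: I2, PPh3, imidazole, CH2Cl2, 0 °C
Reagents that add atoms: iodine, II
Why: Appel-type iodination converts the primary alcohol through its alkoxyphosphonium salt into the iodide by SN2 at a non-stereogenic carbon, giving the C1–C4 unit with C3 in place.

Step 5
Reactants: 7 diethyl L-tartrate
Product: 8 diethyl (2R,3R)-2,3-bis[(tert-butyldimethylsilyl)oxy]butanedioate
Conditions: TBSOTf, 2,6-lutidine, CH2Cl2, 0 °C to rt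
Reagents that add atoms: tert-butyldimethylsilyl trifluoromethanesulfonate, CC(C)(C)[Si](C)(C)OS(=O)(=O)C(F)(F)F
Why: Silylation with the silyl triflate and a hindered base protects both secondary hydroxyls (the future C7 and C8 oxygens) without touching the stereocentres.

Step 6
Reactants: 8 diethyl (2R,3R)-2,3-bis[(tert-butyldimethylsilyl)oxy]butanedioate
Product: 9 (2S,3S)-2,3-bis[(tert-butyldimethylsilyl)oxy]butane-1,4-diol
Conditions: iBu2AlH (5 equiv), CH2Cl2, −78 °C to 0 °C; aq. KNaC4H4O6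
Reagents that add atoms: none
Why: Exhaustive iBu2AlH reduction takes both esters to primary alcohols, and the low temperature with non-basic aluminium alkoxides suppresses 1,2-silyl migration.

Step 7
Reactants: 9 (2S,3S)-2,3-bis[(tert-butyldimethylsilyl)oxy]butane-1,4-diol
Product: 10 (2S,3S)-2,3-bis[(tert-butyldimethylsilyl)oxy]-4-[(4-methoxybenzyl)oxy]butan-1-ol
Conditions: Ag2O, 4-methoxybenzyl chloride, CH2Cl2, rt, dark
Reagents that add atoms: 4-methoxybenzyl chloride, COc1ccc(CCl)cc1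
Why: Ag2O-mediated mono-O-alkylation of a symmetrical diol stops after one etherification under conditions too mild for silyl migration, and the C2 symmetry makes both hydroxyls equivalent.

Step 8
Reactants: 10 (2S,3S)-2,3-bis[(tert-butyldimethylsilyl)oxy]-4-[(4-methoxybenzyl)oxy]butan-1-ol
Product: 11 (2R,3S)-2,3-bis[(tert-butyldimethylsilyl)oxy]-4-[(4-methoxybenzyl)oxy]butanal
Conditions: Dess–Martin periodinane, NaHCO3, CH2Cl2, 0 °C to rt
Reagents that add atoms: none
Why: Buffered Dess–Martin oxidation gives the α-silyloxy aldehyde (C6) without epimerising C7.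

Step 9
Reactants: 11 (2R,3S)-2,3-bis[(tert-butyldimethylsilyl)oxy]-4-[(4-methoxybenzyl)oxy]butanal
Product: 12 1-({[(2S,3S,4E)-2,3-bis[(tert-butyldimethylsilyl)oxy]-5-iodopent-4-en-1-yl]oxy}methyl)-4-methoxybenzene
Conditions: CrCl2, CHI3, THF/1,4-dioxane, 0 °C to rt
Reagents that add atoms: iodoform, IC(I)I
Why: Takai–Utimoto iodoolefination adds the geminal dichromium species to the aldehyde and eliminates to the (E)-alkenyl iodide, which fixes the C5=C6 geometry and adds C5.

Step 10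
Reactants: 6 methyl (3R)-4-iodo-3-methylbutanoate; 12 1-({[(2S,3S,4E)-2,3-bis[(tert-butyldimethylsilyl)oxy]-5-iodopent-4-en-1-yl]oxy}methyl)-4-methoxybenzene
Product: 14 methyl (3S,5E,7S,8S)-7,8-bis[(tert-butyldimethylsilyl)oxy]-9-[(4-methoxybenzyl)oxy]-3-methylnon-5-enoate, via alkylzinc iodide 13 (not isolated)
Conditions: 6, Zn dust, LiCl, THF, 35 °C; then 12, Pd(PPh3)4 (5 mol %), THF, 50 °C
Reagents that add atoms: none
Why: Negishi sp3–sp2 cross-coupling forms C4–C5: zinc inserts into the primary C–I bond without attacking the ester, the alkenyl iodide couples with retention of the (E)-geometry, and C3 is not involved in any bond change.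

Step 11
Reactants: 14 methyl (3S,5E,7S,8S)-7,8-bis[(tert-butyldimethylsilyl)oxy]-9-[(4-methoxybenzyl)oxy]-3-methylnon-5-enoate
Product: 15 methyl (3S,5E,7S,8S)-7,8-bis[(tert-butyldimethylsilyl)oxy]-9-hydroxy-3-methylnon-5-enoate
Conditions: DDQ, CH2Cl2/pH 7 phosphate buffer, 0 °C
Reagents that add atoms: none
Why: Oxidative cleavage of the 4-methoxybenzyl ether by DDQ, through the benzylic oxocarbenium ion and its hydrolysis, frees the C9 hydroxyl while silyl ethers, ester and alkene stay intact.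

Step 12
Reactants: 15 methyl (3S,5E,7S,8S)-7,8-bis[(tert-butyldimethylsilyl)oxy]-9-hydroxy-3-methylnon-5-enoate
Product: 16 methyl (3S,5E,7S,8R)-7,8-bis[(tert-butyldimethylsilyl)oxy]-3-methyl-9-oxonon-5-enoate
Conditions: Dess–Martin periodinane, NaHCO3, CH2Cl2, 0 °C to rt
Reagents that add atoms: none
Why: Buffered Dess–Martin oxidation should give the C9 aldehyde without epimerising the adjacent silyloxy centre C8.

Step 13
Reactants: 16 methyl (3S,5E,7S,8R)-7,8-bis[(tert-butyldimethylsilyl)oxy]-3-methyl-9-oxonon-5-enoate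
Product: 17 methyl (3S,5E,7S,8S,9E)-7,8-bis[(tert-butyldimethylsilyl)oxy]-3-methyl-11-oxoundeca-5,9-dienoate
Conditions: Ph3P=CHCHO, toluene, 70 °C
Reagents that add atoms: (triphenylphosphoranylidene)acetaldehyde, O=CC=P(c1ccccc1)(c1ccccc1)c1ccccc1
Why: The Wittig reaction of the stabilised formyl ylide adds C10 and C11 and should give the (E)-enal, so that C9=C10 is fixed before the union.

Step 14
Reactants: 17 methyl (3S,5E,7S,8S,9E)-7,8-bis[(tert-butyldimethylsilyl)oxy]-3-methyl-11-oxoundeca-5,9-dienoate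
Product: 18 methyl (3S,5E,7S,8S,9E)-7,8-bis[(tert-butyldimethylsilyl)oxy]-11-hydroxy-3-methylundeca-5,9-dienoate
Conditions: NaBH4, CeCl3·7H2O, MeOH, −40 °C
Reagents that add atoms: none
Why: Luche reduction delivers hydride 1,2 to the enal only, leaving the saturated methyl ester at C1 and the alkene geometry unchanged.

Step 15
Reactants: 18 methyl (3S,5E,7S,8S,9E)-7,8-bis[(tert-butyldimethylsilyl)oxy]-11-hydroxy-3-methylundeca-5,9-dienoate
Product: 19 methyl (3S,5E,7S,8S,9E)-11-bromo-7,8-bis[(tert-butyldimethylsilyl)oxy]-3-methylundeca-5,9-dienoate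
Conditions: CBr4, PPh3, 2,6-lutidine, CH2Cl2, −20 °C
Reagents that add atoms: carbon tetrabromide, BrC(Br)(Br)Br
Why: Appel bromination substitutes the primary allylic alcohol by SN2 at C11 under buffered, near-neutral conditions, so allylic transposition towards the hindered C9 is not expected.

Step 16
Reactants: 19 methyl (3S,5E,7S,8S,9E)-11-bromo-7,8-bis[(tert-butyldimethylsilyl)oxy]-3-methylundeca-5,9-dienoate; 3 (2R,5R)-2,5-dimethylthiolane
Product: 20 (2R,5R)-1-[(2E,4S,5S,6E,9S)-4,5-bis[(tert-butyldimethylsilyl)oxy]-11-methoxy-9-methyl-11-oxoundeca-2,6-dien-1-yl]-2,5-dimethylthiolan-1-ium tetrafluoroborate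
Conditions: 3 (3 equiv), AgBF4, CH2Cl2, −30 °C to rt, dark
Reagents that add atoms: silver tetrafluoroborate, [Ag+].F[B-](F)(F)F
Why: S-alkylation of the sulfide by the allylic bromide is driven by precipitation of silver bromide, and because the two lone pairs of the C2-symmetric thiolane are homotopic a single salt without a sulfur stereocentre should result.

**C12–C23 aldehyde**

Step 17
Reactants: 21 pent-3-yn-1-ol
Product: 22 (3E)-pent-3-en-1-ol
Conditions: Na, NH3 (l), THF, −33 °C; NH4Cl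
Reagents that add atoms: none
Why: Dissolving-metal reduction of the internal alkyne passes through the trans-vinyl anion and sets the (E)-geometry of the future C21=C22 alkene.

Step 18
Reactants: 22 (3E)-pent-3-en-1-ol
Product: 23 5-[(3E)-pent-3-en-1-ylsulfanyl]-1-phenyl-1H-tetrazole
Conditions: 1-phenyl-1H-tetrazole-5-thiol, PPh3, DIAD, THF, 0 °C to rt
Reagents that add atoms: 1-phenyl-1H-tetrazole-5-thiol, Sc1nnnn1-c1ccccc1
Why: Mitsunobu thioetherification of the primary alcohol with the acidic heteroaryl thiol installs the sulfur needed for the olefination.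

Step 19
Reactants: 23 5-[(3E)-pent-3-en-1-ylsulfanyl]-1-phenyl-1H-tetrazole
Product: 24 5-[(3E)-pent-3-ene-1-sulfonyl]-1-phenyl-1H-tetrazole
Conditions: (NH4)6Mo7O24·4H2O (cat.), 30% H2O2, EtOH, 0 °C to rt
Reagents that add atoms: hydrogen peroxide, OO
Why: Molybdate-catalysed peroxide oxidation takes the sulfide to the sulfone and does not epoxidise the isolated 1,2-disubstituted alkene.

Step 20
Reactants: 5 methyl (3R)-4-hydroxy-3-methylbutanoate
Product: 25 methyl (3R)-3-methyl-4-oxobutanoate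
Conditions: Dess–Martin periodinane, NaHCO3, CH2Cl2, 0 °C
Reagents that add atoms: none
Why: Buffered Dess–Martin oxidation gives the α-methyl aldehyde (C18) under conditions that should not epimerise C17; the volatile aldehyde is used in solution.

Step 21
Reactants: 24 5-[(3E)-pent-3-ene-1-sulfonyl]-1-phenyl-1H-tetrazole; 25 methyl (3R)-3-methyl-4-oxobutanoate
Product: 27 methyl (3R,4E,7E)-3-methylnona-4,7-dienoate, via potassium sulfonyl carbanion 26 (not isolated)
Conditions: 24, KN(SiMe3)2, DME, −60 °C; then 25, −60 °C to rt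
Reagents that add atoms: none
Why: Julia–Kocienski olefination (addition, Smiles rearrangement, loss of SO2 and tetrazolate) with a potassium counter-ion in DME should give the (E)-alkene C18=C19; the pre-formed sulfonyl anion adds to the aldehyde faster than it enolises it or attacks the ester.

Step 22
Reactants: 27 methyl (3R,4E,7E)-3-methylnona-4,7-dienoate
Product: 28 (3R,4E,7E)-3-methylnona-4,7-dienal
Conditions: iBu2AlH (1.05 equiv), CH2Cl2, −78 °C; MeOH, aq. KNaC4H4O6
Reagents that add atoms: none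
Why: Partial reduction of the methyl ester stops at the aluminium hemiacetal at −78 °C and releases the C15 aldehyde on work-up.

Step 23
Reactants: 29 prop-2-en-1-ol
Product: 30 1-methoxy-4-[(prop-2-en-1-yloxy)methyl]benzene
Conditions: NaH, THF/DMF, 0 °C; 4-methoxybenzyl chloride, Bu4NI (cat.), rt
Reagents that add atoms: 4-methoxybenzyl chloride, COc1ccc(CCl)cc1
Why: Williamson etherification of the alkoxide with the benzylic chloride gives the allyl ether that carries C12–C14 and the C14 protecting group.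

Step 24
Reactants: 28 (3R,4E,7E)-3-methylnona-4,7-dienal; 30 1-methoxy-4-[(prop-2-en-1-yloxy)methyl]benzene
Product: 33 (3S,4S,6R,7E,10E)-3-[(4-methoxybenzyl)oxy]-6-methyldodeca-1,7,10-trien-4-ol, via alkoxyallylborane 31 (not isolated), via borinate 32 (not isolated)
Conditions: 30, s-BuLi, THF, −78 °C; (+)-Ipc2BOMe; BF3·OEt2; 28, −78 °C; then NaOH, H2O2, 0 °C to rt
Reagents that add atoms: none
Why: In this Brown γ-alkoxyallylboration the lithium-chelated (Z)-alkoxyallyl anion gives the (Z)-borane 31, which adds through a closed chair transition state to give the syn adduct; the isopinocampheyl groups from (−)-α-pinene direct it to the Re face of the aldehyde, so C14 and C15 should be set as (14S,15S) independently of C17.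

Step 25
Reactants: 33 (3S,4S,6R,7E,10E)-3-[(4-methoxybenzyl)oxy]-6-methyldodeca-1,7,10-trien-4-ol
Product: 34 tert-butyl{[(3S,4S,6R,7E,10E)-3-[(4-methoxybenzyl)oxy]-6-methyldodeca-1,7,10-trien-4-yl]oxy}dimethylsilane
Conditions: TBSOTf, 2,6-lutidine, CH2Cl2, −78 °C to 0 °C
Reagents that add atoms: tert-butyldimethylsilyl trifluoromethanesulfonate, CC(C)(C)[Si](C)(C)OS(=O)(=O)C(F)(F)F
Why: Silylation of the hindered secondary C15 hydroxyl with the silyl triflate differentiates it from the C14 oxygen, which stays as the oxidatively removable benzyl-type ether.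

Step 26
Reactants: 34 tert-butyl{[(3S,4S,6R,7E,10E)-3-[(4-methoxybenzyl)oxy]-6-methyldodeca-1,7,10-trien-4-yl]oxy}dimethylsilane
Product: 36 (3S,4S,6R,7E,10E)-4-[(tert-butyldimethylsilyl)oxy]-3-[(4-methoxybenzyl)oxy]-6-methyldodeca-7,10-dien-1-ol, via B-alkyl-9-borabicyclononane 35 (not isolated)
Conditions: 9-borabicyclo[3.3.1]nonane, THF, 0 °C to rt; then NaOH, H2O2, 0 °C
Reagents that add atoms: hydrogen peroxide, OO
Why: Hydroboration–oxidation with the bulky dialkylborane is anti-Markovnikov and selective for the monosubstituted alkene over the two 1,2-disubstituted ones, placing the hydroxyl on C12.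

Step 27
Reactants: 36 (3S,4S,6R,7E,10E)-4-[(tert-butyldimethylsilyl)oxy]-3-[(4-methoxybenzyl)oxy]-6-methyldodeca-7,10-dien-1-ol
Product: 37 (3S,4S,6R,7E,10E)-4-[(tert-butyldimethylsilyl)oxy]-3-[(4-methoxybenzyl)oxy]-6-methyldodeca-7,10-dienal
Conditions: Dess–Martin periodinane, NaHCO3, CH2Cl2, 0 °C
Reagents that add atoms: none
Why: Buffered Dess–Martin oxidation gives the β-alkoxy aldehyde (C12) without β-elimination; it is used directly in the union.

**Union and endgame**

Step 28
Reactants: 20 (2R,5R)-1-[(2E,4S,5S,6E,9S)-4,5-bis[(tert-butyldimethylsilyl)oxy]-11-methoxy-9-methyl-11-oxoundeca-2,6-dien-1-yl]-2,5-dimethylthiolan-1-ium tetrafluoroborate; 37 (3S,4S,6R,7E,10E)-4-[(tert-butyldimethylsilyl)oxy]-3-[(4-methoxybenzyl)oxy]-6-methyldodeca-7,10-dienal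
Product: 40 methyl (3S,5E,7S,8S,9E,11S,12S,14S,15S,17R,18E,21E)-7,8,15-tris[(tert-butyldimethylsilyl)oxy]-11,12-epoxy-14-[(4-methoxybenzyl)oxy]-3,17-dimethyltricosa-5,9,18,21-tetraenoate, via sulfonium ylide 38 (not isolated), via anti betaine 39 (not isolated)
Conditions: 20 (1.3 equiv) and 37 in CH2Cl2, −78 °C; phosphazene base P2-Et [EtN=P(NMe2)2–N=P(NMe2)3] (1.3 equiv) added slowly; −78 °C to −40 °C
Reagents that add atoms: none
Why: The phosphazene base removes the C11 proton, the only C–H that is both allylic and alpha to sulfonium, and the semistabilised ylide 38 adds through C11 to the carbonyl carbon C12 of 37 to give the anti betaine 39, whose alkoxide displaces the thiolane from C11 with inversion. The closest known reaction type is the asymmetric Corey–Chaykovsky epoxidation of aldehydes with allylic and benzylic ylides of C2-symmetric 2,5-dialkylthiolanes. The oxirane closes by 3-exo-tet substitution, after C11–C12 has formed and by making C11–O. The trans relation of C11 and C12 should follow from fast, irreversible collapse of the anti betaine while the syn betaine reverts to ylide and aldehyde, and the (11S,12S) configuration is assigned to control by the (2R,5R)-thiolane, whose ring methyl groups fix the ylide conformation and expose one face of C11. The step needs alpha- rather than gamma-attack of the ylide and ylide formation in the presence of an enolisable ester and aldehyde: the C8 silyloxy group shields C9, the sulfonium C–H is far more acidic than the ester alpha-C–H, and slow addition of a non-nucleophilic, salt-free base at −78 °C to the premixed partners keeps base and ylide concentrations low enough to spare the beta-alkoxy aldehyde.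

Step 29
Reactants: 40 methyl (3S,5E,7S,8S,9E,11S,12S,14S,15S,17R,18E,21E)-7,8,15-tris[(tert-butyldimethylsilyl)oxy]-11,12-epoxy-14-[(4-methoxybenzyl)oxy]-3,17-dimethyltricosa-5,9,18,21-tetraenoate
Product: 41 (3S,5E,7S,8S,9E,11S,12S,14S,15S,17R,18E,21E)-7,8,15-tris[(tert-butyldimethylsilyl)oxy]-11,12-epoxy-14-[(4-methoxybenzyl)oxy]-3,17-dimethyltricosa-5,9,18,21-tetraenoic acid
Conditions: LiOH·H2O, THF/MeOH/H2O, 0 °C to rt; aq. NaH2PO4 to pH 5
Reagents that add atoms: lithium hydroxide, [Li+].[OH-]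
Why: Saponification of the unhindered methyl ester is done while every hydroxyl is still protected, so that neither silyl migration to O14 nor alkoxide attack on the oxirane can occur, and the mild acidification spares the vinyl oxirane.

Step 30
Reactants: 41 (3S,5E,7S,8S,9E,11S,12S,14S,15S,17R,18E,21E)-7,8,15-tris[(tert-butyldimethylsilyl)oxy]-11,12-epoxy-14-[(4-methoxybenzyl)oxy]-3,17-dimethyltricosa-5,9,18,21-tetraenoic acid
Product: 42 (3S,5E,7S,8S,9E,11S,12S,14S,15S,17R,18E,21E)-7,8,15-tris[(tert-butyldimethylsilyl)oxy]-11,12-epoxy-14-hydroxy-3,17-dimethyltricosa-5,9,18,21-tetraenoic acid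
Conditions: DDQ, CH2Cl2/pH 7 phosphate buffer, 0 °C
Reagents that add atoms: none
Why: Buffered DDQ cleavage of the 4-methoxybenzyl ether frees only the C14 hydroxyl under neutral conditions that avoid acid-promoted opening of the vinyl oxirane by that hydroxyl.

Step 31
Reactants: 42 (3S,5E,7S,8S,9E,11S,12S,14S,15S,17R,18E,21E)-7,8,15-tris[(tert-butyldimethylsilyl)oxy]-11,12-epoxy-14-hydroxy-3,17-dimethyltricosa-5,9,18,21-tetraenoic acid
Product: 44 7,8,15-tris-O-(tert-butyldimethylsilyl)iriomoteolide 3a, via mixed anhydride 43 (not isolated)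
Conditions: 2,4,6-trichlorobenzoyl chloride, Et3N, THF, rt; then slow addition to DMAP, toluene, rt to 40 °C (about 1 mM)
Reagents that add atoms: none
Why: Yamaguchi macrolactonisation activates C1 as the mixed anhydride and, under high dilution with acyl transfer through the acylpyridinium ion, should close the 15-membered ring on the only free hydroxyl (O14) with retention at C14.

Step 32
Reactants: 44 7,8,15-tris-O-(tert-butyldimethylsilyl)iriomoteolide 3a
Product: 45 iriomoteolide 3a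
Conditions: HF·pyridine, pyridine, THF, 0 °C to rt
Reagents that add atoms: none
Why: Fluoride-mediated desilylation buffered with excess pyridine should remove the two allylic silyl ethers and the C15 silyl ether while avoiding both the basic conditions that cause acyl migration from O14 to O15 and the strong acid that would open the vinyl oxirane.

**Compound list**

1 | (2S,5S)-hexane-2,5-diol | C[C@H](O)CC[C@H](C)O | starting material
2 | (2S,5S)-hexane-2,5-diyl dimethanesulfonate | C[C@H](OS(C)(=O)=O)CC[C@H](C)OS(C)(=O)=O | intermediate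
3 | (2R,5R)-2,5-dimethylthiolane | C[C@@H]1CC[C@@H](C)S1 | intermediate
4 | (2R)-4-methoxy-2-methyl-4-oxobutanoic acid [(R)-2-methylsuccinic acid 4-methyl ester] | OC(=O)[C@H](C)CC(=O)OC | starting material
5 | methyl (3R)-4-hydroxy-3-methylbutanoate | OC[C@H](C)CC(=O)OC | intermediate
6 | methyl (3R)-4-iodo-3-methylbutanoate | IC[C@H](C)CC(=O)OC | intermediate
7 | diethyl L-tartrate [diethyl (2R,3R)-2,3-dihydroxybutanedioate] | CCOC(=O)[C@H](O)[C@@H](O)C(=O)OCC | starting material
8 | diethyl (2R,3R)-2,3-bis[(tert-butyldimethylsilyl)oxy]butanedioate | CCOC(=O)[C@H](O[Si](C)(C)C(C)(C)C)[C@@H](O[Si](C)(C)C(C)(C)C)C(=O)OCC | intermediate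
9 | (2S,3S)-2,3-bis[(tert-butyldimethylsilyl)oxy]butane-1,4-diol | OC[C@H](O[Si](C)(C)C(C)(C)C)[C@@H](O[Si](C)(C)C(C)(C)C)CO | intermediate
10 | (2S,3S)-2,3-bis[(tert-butyldimethylsilyl)oxy]-4-[(4-methoxybenzyl)oxy]butan-1-ol | COc1ccc(COC[C@H](O[Si](C)(C)C(C)(C)C)[C@@H](O[Si](C)(C)C(C)(C)C)CO)cc1 | intermediate
11 | (2R,3S)-2,3-bis[(tert-butyldimethylsilyl)oxy]-4-[(4-methoxybenzyl)oxy]butanal | COc1ccc(COC[C@H](O[Si](C)(C)C(C)(C)C)[C@@H](O[Si](C)(C)C(C)(C)C)C=O)cc1 | intermediate
12 | 1-({[(2S,3S,4E)-2,3-bis[(tert-butyldimethylsilyl)oxy]-5-iodopent-4-en-1-yl]oxy}methyl)-4-methoxybenzene | COc1ccc(COC[C@H](O[Si](C)(C)C(C)(C)C)[C@@H](O[Si](C)(C)C(C)(C)C)/C=C/I)cc1 | intermediate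
13 | [(2R)-4-methoxy-2-methyl-4-oxobutyl]zinc iodide | COC(=O)C[C@@H](C)C[Zn]I | intermediate (not isolated)
14 | methyl (3S,5E,7S,8S)-7,8-bis[(tert-butyldimethylsilyl)oxy]-9-[(4-methoxybenzyl)oxy]-3-methylnon-5-enoate | COc1ccc(COC[C@H](O[Si](C)(C)C(C)(C)C)[C@@H](O[Si](C)(C)C(C)(C)C)/C=C/C[C@H](C)CC(=O)OC)cc1 | intermediate
15 | methyl (3S,5E,7S,8S)-7,8-bis[(tert-butyldimethylsilyl)oxy]-9-hydroxy-3-methylnon-5-enoate | OC[C@H](O[Si](C)(C)C(C)(C)C)[C@@H](O[Si](C)(C)C(C)(C)C)/C=C/C[C@H](C)CC(=O)OC | intermediate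
16 | methyl (3S,5E,7S,8R)-7,8-bis[(tert-butyldimethylsilyl)oxy]-3-methyl-9-oxonon-5-enoate | O=C[C@H](O[Si](C)(C)C(C)(C)C)[C@@H](O[Si](C)(C)C(C)(C)C)/C=C/C[C@H](C)CC(=O)OC | intermediate
17 | methyl (3S,5E,7S,8S,9E)-7,8-bis[(tert-butyldimethylsilyl)oxy]-3-methyl-11-oxoundeca-5,9-dienoate | O=C/C=C/[C@H](O[Si](C)(C)C(C)(C)C)[C@@H](O[Si](C)(C)C(C)(C)C)/C=C/C[C@H](C)CC(=O)OC | intermediate
18 | methyl (3S,5E,7S,8S,9E)-7,8-bis[(tert-butyldimethylsilyl)oxy]-11-hydroxy-3-methylundeca-5,9-dienoate | OC/C=C/[C@H](O[Si](C)(C)C(C)(C)C)[C@@H](O[Si](C)(C)C(C)(C)C)/C=C/C[C@H](C)CC(=O)OC | intermediate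
19 | methyl (3S,5E,7S,8S,9E)-11-bromo-7,8-bis[(tert-butyldimethylsilyl)oxy]-3-methylundeca-5,9-dienoate | BrC/C=C/[C@H](O[Si](C)(C)C(C)(C)C)[C@@H](O[Si](C)(C)C(C)(C)C)/C=C/C[C@H](C)CC(=O)OC | intermediate
20 | (2R,5R)-1-[(2E,4S,5S,6E,9S)-4,5-bis[(tert-butyldimethylsilyl)oxy]-11-methoxy-9-methyl-11-oxoundeca-2,6-dien-1-yl]-2,5-dimethylthiolan-1-ium tetrafluoroborate | C[C@@H]1CC[C@@H](C)[S+]1C/C=C/[C@H](O[Si](C)(C)C(C)(C)C)[C@@H](O[Si](C)(C)C(C)(C)C)/C=C/C[C@H](C)CC(=O)OC.F[B-](F)(F)F | intermediate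
21 | pent-3-yn-1-ol | CC#CCCO | starting material
22 | (3E)-pent-3-en-1-ol | C/C=C/CCO | intermediate
23 | 5-[(3E)-pent-3-en-1-ylsulfanyl]-1-phenyl-1H-tetrazole | C/C=C/CCSc1nnnn1-c1ccccc1 | intermediate
24 | 5-[(3E)-pent-3-ene-1-sulfonyl]-1-phenyl-1H-tetrazole | C/C=C/CCS(=O)(=O)c1nnnn1-c1ccccc1 | intermediate
25 | methyl (3R)-3-methyl-4-oxobutanoate | O=C[C@H](C)CC(=O)OC | intermediate
26 | potassium (3E)-1-[(1-phenyl-1H-tetrazol-5-yl)sulfonyl]pent-3-en-1-ide | C/C=C/C[CH-]S(=O)(=O)c1nnnn1-c1ccccc1.[K+] | intermediate (not isolated)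
27 | methyl (3R,4E,7E)-3-methylnona-4,7-dienoate | C/C=C/C/C=C/[C@H](C)CC(=O)OC | intermediate
28 | (3R,4E,7E)-3-methylnona-4,7-dienal | C/C=C/C/C=C/[C@H](C)CC=O | intermediate
29 | prop-2-en-1-ol | C=CCO | starting material
30 | 1-methoxy-4-[(prop-2-en-1-yloxy)methyl]benzene | C=CCOCc1ccc(OC)cc1 | intermediate
31 | [(2Z)-3-[(4-methoxybenzyl)oxy]prop-2-en-1-yl]bis[(1S,2R,3S,5S)-isopinocampheyl]borane | COc1ccc(CO/C=C\CB([C@H]2C[C@H]3C[C@@H]([C@@H]2C)C3(C)C)[C@H]2C[C@H]3C[C@@H]([C@@H]2C)C3(C)C)cc1 | intermediate (not isolated)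
32 | bis[(1S,2R,3S,5S)-isopinocampheyl]borinic ester of 33 | C/C=C/C/C=C/[C@H](C)C[C@H](OB([C@H]1C[C@H]2C[C@@H]([C@@H]1C)C2(C)C)[C@H]1C[C@H]2C[C@@H]([C@@H]1C)C2(C)C)[C@@H](OCc1ccc(OC)cc1)C=C | intermediate (not isolated)
33 | (3S,4S,6R,7E,10E)-3-[(4-methoxybenzyl)oxy]-6-methyldodeca-1,7,10-trien-4-ol | C/C=C/C/C=C/[C@H](C)C[C@H](O)[C@@H](OCc1ccc(OC)cc1)C=C | intermediate
34 | tert-butyl{[(3S,4S,6R,7E,10E)-3-[(4-methoxybenzyl)oxy]-6-methyldodeca-1,7,10-trien-4-yl]oxy}dimethylsilane | C/C=C/C/C=C/[C@H](C)C[C@H](O[Si](C)(C)C(C)(C)C)[C@@H](OCc1ccc(OC)cc1)C=C | intermediate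
35 | 9-[(3S,4S,6R,7E,10E)-4-[(tert-butyldimethylsilyl)oxy]-3-[(4-methoxybenzyl)oxy]-6-methyldodeca-7,10-dien-1-yl]-9-borabicyclo[3.3.1]nonane | C/C=C/C/C=C/[C@H](C)C[C@H](O[Si](C)(C)C(C)(C)C)[C@@H](OCc1ccc(OC)cc1)CCB1C2CCCC1CCC2 | intermediate (not isolated)
36 | (3S,4S,6R,7E,10E)-4-[(tert-butyldimethylsilyl)oxy]-3-[(4-methoxybenzyl)oxy]-6-methyldodeca-7,10-dien-1-ol | C/C=C/C/C=C/[C@H](C)C[C@H](O[Si](C)(C)C(C)(C)C)[C@@H](OCc1ccc(OC)cc1)CCO | intermediate
37 | (3S,4S,6R,7E,10E)-4-[(tert-butyldimethylsilyl)oxy]-3-[(4-methoxybenzyl)oxy]-6-methyldodeca-7,10-dienal | C/C=C/C/C=C/[C@H](C)C[C@H](O[Si](C)(C)C(C)(C)C)[C@@H](OCc1ccc(OC)cc1)CC=O | intermediate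
38 | C11 ylide of 20 [(2R,5R)-2,5-dimethylthiolanium allylide] | C[C@@H]1CC[C@@H](C)[S+]1[CH-]/C=C/[C@H](O[Si](C)(C)C(C)(C)C)[C@@H](O[Si](C)(C)C(C)(C)C)/C=C/C[C@H](C)CC(=O)OC | intermediate (not isolated)
39 | anti betaine (C12 alkoxide, C11 thiolanium) from 38 and 37 | C/C=C/C/C=C/[C@H](C)C[C@H](O[Si](C)(C)C(C)(C)C)[C@@H](OCc1ccc(OC)cc1)C[C@H]([O-])[C@H]([S+]1[C@H](C)CC[C@H]1C)/C=C/[C@H](O[Si](C)(C)C(C)(C)C)[C@@H](O[Si](C)(C)C(C)(C)C)/C=C/C[C@H](C)CC(=O)OC | intermediate (not isolated)
40 | methyl (3S,5E,7S,8S,9E,11S,12S,14S,15S,17R,18E,21E)-7,8,15-tris[(tert-butyldimethylsilyl)oxy]-11,12-epoxy-14-[(4-methoxybenzyl)oxy]-3,17-dimethyltricosa-5,9,18,21-tetraenoate | C/C=C/C/C=C/[C@H](C)C[C@H](O[Si](C)(C)C(C)(C)C)[C@@H](OCc1ccc(OC)cc1)C[C@@H]2O[C@H]2/C=C/[C@H](O[Si](C)(C)C(C)(C)C)[C@@H](O[Si](C)(C)C(C)(C)C)/C=C/C[C@H](C)CC(=O)OC | intermediate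
41 | (3S,5E,7S,8S,9E,11S,12S,14S,15S,17R,18E,21E)-7,8,15-tris[(tert-butyldimethylsilyl)oxy]-11,12-epoxy-14-[(4-methoxybenzyl)oxy]-3,17-dimethyltricosa-5,9,18,21-tetraenoic acid | C/C=C/C/C=C/[C@H](C)C[C@H](O[Si](C)(C)C(C)(C)C)[C@@H](OCc1ccc(OC)cc1)C[C@@H]2O[C@H]2/C=C/[C@H](O[Si](C)(C)C(C)(C)C)[C@@H](O[Si](C)(C)C(C)(C)C)/C=C/C[C@H](C)CC(=O)O | intermediate
42 | (3S,5E,7S,8S,9E,11S,12S,14S,15S,17R,18E,21E)-7,8,15-tris[(tert-butyldimethylsilyl)oxy]-11,12-epoxy-14-hydroxy-3,17-dimethyltricosa-5,9,18,21-tetraenoic acid | C/C=C/C/C=C/[C@H](C)C[C@H](O[Si](C)(C)C(C)(C)C)[C@@H](O)C[C@@H]1O[C@H]1/C=C/[C@H](O[Si](C)(C)C(C)(C)C)[C@@H](O[Si](C)(C)C(C)(C)C)/C=C/C[C@H](C)CC(=O)O | intermediate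
43 | mixed anhydride of 42 with 2,4,6-trichlorobenzoic acid | C/C=C/C/C=C/[C@H](C)C[C@H](O[Si](C)(C)C(C)(C)C)[C@@H](O)C[C@@H]1O[C@H]1/C=C/[C@H](O[Si](C)(C)C(C)(C)C)[C@@H](O[Si](C)(C)C(C)(C)C)/C=C/C[C@H](C)CC(=O)OC(=O)c1c(Cl)cc(Cl)cc1Cl | intermediate (not isolated)
44 | 7,8,15-tris-O-(tert-butyldimethylsilyl)iriomoteolide 3a | C/C=C/C/C=C/[C@H](C)C[C@H](O[Si](C)(C)C(C)(C)C)[C@@H]1C[C@@H]2O[C@H]2/C=C/[C@H](O[Si](C)(C)C(C)(C)C)[C@@H](O[Si](C)(C)C(C)(C)C)/C=C/C[C@H](C)CC(=O)O1 | intermediate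
45 | iriomoteolide 3a | C/C=C/C/C=C/[C@H](C)C[C@H](O)[C@@H]1C[C@@H]2O[C@H]2/C=C/[C@H](O)[C@@H](O)/C=C/C[C@H](C)CC(=O)O1 | target

**Step count**

Total: 32 steps. Longest linear sequence: 17 steps (from diethyl L-tartrate 7: steps 5–16, then 28–32).

**Steps most likely to fail, with fallbacks**

Step 28 (ylide epoxidation). What may go wrong: betaine formation from the hindered, γ-oxygenated ylide may be slow. Base-induced β-elimination of the 4-methoxybenzyloxy group from the aldehyde, or loss of trans and facial selectivity, could then compete. The fallback sets out from bromide 19 and aldehyde 37 and replaces the sulfonium ylide by a more nucleophilic arsonium ylide. Triphenylarsine and AgBF4 in CH2Cl2 would convert 19 into the allylic triphenylarsonium tetrafluoroborate F1. Deprotonation with KN(SiMe3)2 in THF at −78 °C and addition of 37 should give trans-vinyl oxiranes, as semistabilised allylic arsonium ylides do, but without facial control. Compound 40 would therefore be accompanied by its (11R,12R)-diastereomer F2, to be removed by chromatography. The fallback comes back to the route at 40.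

Step 31 (macrolactonisation). What may go wrong: intermolecular acylation may outrun ring closure, or chloride, carboxylate or the acylpyridinium salt may open the vinyl oxirane under the basic activation. The fallback sets out from seco acid 42 and changes the activation to a neutral double activation. 2,2′-Dipyridyl disulfide and PPh3 in CH2Cl2 would give the S-(pyridin-2-yl) thioester F3. Slow addition of F3 to toluene at 80–100 °C under high dilution (Corey–Nicolaou lactonisation, no base, no chloride) should close the ring. The fallback comes back at 44.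

Step 24 (γ-alkoxyallylboration). What may go wrong: benzylic metalation and Wittig rearrangement of the lithiated allyl ether may compete with allylic metalation, leaving too little of the (Z)-borane and eroding the syn selectivity. The fallback sets out from aldehyde 28 and builds the syn C14/C15 pair by an Evans syn-glycolate aldol reaction.
- (4R)-4-Benzyl-1,3-oxazolidin-2-one would be N-acylated with [(4-methoxybenzyl)oxy]acetyl chloride to give the imide F4.
- Its dibutylboron enolate (Bu2BOTf, Et3N, CH2Cl2, −78 °C) would add to 28 to give the syn aldol F5.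
- Silylation (TBSOTf, 2,6-lutidine) would give the silyl ether F6.
- LiBH4 would cleave the auxiliary to give the primary alcohol F7.
- Dess–Martin oxidation would give the α-alkoxy aldehyde F8.
- Methylenation with Ph3P=CH2 at low temperature would give 34, where the fallback comes back to the route.

**Further compounds**

F1 | step 28 | [(2E,4S,5S,6E,9S)-4,5-bis[(tert-butyldimethylsilyl)oxy]-11-methoxy-9-methyl-11-oxoundeca-2,6-dien-1-yl]triphenylarsonium tetrafluoroborate | c1ccccc1[As+](c1ccccc1)(c1ccccc1)C/C=C/[C@H](O[Si](C)(C)C(C)(C)C)[C@@H](O[Si](C)(C)C(C)(C)C)/C=C/C[C@H](C)CC(=O)OC.F[B-](F)(F)F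
F2 | step 28 | (11R,12R)-diastereomer of 40 | C/C=C/C/C=C/[C@H](C)C[C@H](O[Si](C)(C)C(C)(C)C)[C@@H](OCc1ccc(OC)cc1)C[C@H]2O[C@@H]2/C=C/[C@H](O[Si](C)(C)C(C)(C)C)[C@@H](O[Si](C)(C)C(C)(C)C)/C=C/C[C@H](C)CC(=O)OC
F3 | step 31 | S-(pyridin-2-yl) thioester of seco acid 42 | C/C=C/C/C=C/[C@H](C)C[C@H](O[Si](C)(C)C(C)(C)C)[C@@H](O)C[C@@H]1O[C@H]1/C=C/[C@H](O[Si](C)(C)C(C)(C)C)[C@@H](O[Si](C)(C)C(C)(C)C)/C=C/C[C@H](C)CC(=O)Sc1ccccn1
F4 | step 24 | (4R)-4-benzyl-3-{[(4-methoxybenzyl)oxy]acetyl}-1,3-oxazolidin-2-one | COc1ccc(COCC(=O)N2[C@H](Cc3ccccc3)COC2=O)cc1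
F5 | step 24 | (4R)-4-benzyl-3-[(2R,3S,5R,6E,9E)-3-hydroxy-2-[(4-methoxybenzyl)oxy]-5-methylundeca-6,9-dienoyl]-1,3-oxazolidin-2-one | C/C=C/C/C=C/[C@H](C)C[C@H](O)[C@@H](OCc1ccc(OC)cc1)C(=O)N1[C@H](Cc2ccccc2)COC1=O
F6 | step 24 | (4R)-4-benzyl-3-[(2R,3S,5R,6E,9E)-3-[(tert-butyldimethylsilyl)oxy]-2-[(4-methoxybenzyl)oxy]-5-methylundeca-6,9-dienoyl]-1,3-oxazolidin-2-one | C/C=C/C/C=C/[C@H](C)C[C@H](O[Si](C)(C)C(C)(C)C)[C@@H](OCc1ccc(OC)cc1)C(=O)N1[C@H](Cc2ccccc2)COC1=O
F7 | step 24 | (2S,3S,5R,6E,9E)-3-[(tert-butyldimethylsilyl)oxy]-2-[(4-methoxybenzyl)oxy]-5-methylundeca-6,9-dien-1-ol | C/C=C/C/C=C/[C@H](C)C[C@H](O[Si](C)(C)C(C)(C)C)[C@@H](OCc1ccc(OC)cc1)CO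
F8 | step 24 | (2R,3S,5R,6E,9E)-3-[(tert-butyldimethylsilyl)oxy]-2-[(4-methoxybenzyl)oxy]-5-methylundeca-6,9-dienal | C/C=C/C/C=C/[C@H](C)C[C@H](O[Si](C)(C)C(C)(C)C)[C@@H](OCc1ccc(OC)cc1)C=O
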